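**Retrosynthetic overview**
- Marchantin C comes from its di-O-methyl ether by a final double O-demethylation.
- The 18-membered ring and the meta-substituted ring D are formed together, last, by an intramolecular 2-pyranone/vinyl sulfone [4+2] cycloaddition followed by loss of CO2 and of benzenesulfinic acid.
- The open-chain precursor is joined at the ring B–ring C ethylene bridge by hydroboration/B-alkyl Suzuki coupling of a styrene with an aryl iodide.
- The styrene half comes from SNAr of 3-hydroxy-2-pyranone on 2-fluoro-3-methoxybenzaldehyde, then methylenation. The iodide half comes from 5-bromo-2-methoxyphenol by Heck reaction, Chan–Lam arylation and HWE olefination.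
- Rings A, B and C are bought as benzenes; ring D and the macrocycle are built in the same step.

Assumption: 3-hydroxy-2H-pyran-2-one is taken as a purchasable material (it is one step from mucic acid); the target has no stereocentre, so no stereocontrol is needed.

**Step 1**
Reactants: 1 3-hydroxy-2H-pyran-2-one; 2 2-fluoro-3-methoxybenzaldehyde
Product: 3 3-(2-formyl-6-methoxyphenoxy)-2H-pyran-2-one
Conditions: K2CO3, DMF, 90 °C
Reagents that add atoms: none
Why: SNAr, in which the ortho-formyl group activates the C–F bond toward the potassium pyran-3-olate (an oxygen nucleophile that is routinely O-alkylated under the same base), giving the hindered aryl pyranonyl ether directly.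

**Step 2**
Reactants: 3 3-(2-formyl-6-methoxyphenoxy)-2H-pyran-2-one
Product: 4 3-(2-ethenyl-6-methoxyphenoxy)-2H-pyran-2-one
Conditions: Ph3PCH3Br, KHMDS, THF, −78 to 0 °C
Reagents that add atoms: methyltriphenylphosphonium bromide, C[P+](c1ccccc1)(c1ccccc1)c1ccccc1.[Br-]
Why: Wittig methylenation, in which one equivalent of ylide at low temperature attacks the aldehyde much faster than the pyranone carbonyl and gives the styrene needed for hydroboration.

**Step 3**
Reactants: 5 5-bromo-2-methoxyphenol; 6 prop-2-en-1-ol (allyl alcohol)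
Product: 7 3-(3-hydroxy-4-methoxyphenyl)propanal
Conditions: Pd(OAc)2 (5 mol %), Bu4NCl, NaHCO3, DMF, 100 °C
Reagents that add atoms: none
Why: Mizoroki–Heck reaction under Jeffery conditions, in which aryl–Pd adds to the terminal alkene carbon and β-hydride elimination toward the carbinol gives the enol and hence the 3-arylpropanal, the free phenol being tolerated by the weak base.

**Step 4**
Reactants: 7 3-(3-hydroxy-4-methoxyphenyl)propanal; 8 (4-iodophenyl)boronic acid
Product: 9 3-[3-(4-iodophenoxy)-4-methoxyphenyl]propanal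
Conditions: Cu(OAc)2 (20 mol %), pyridine, 4 Å MS, O2 (1 atm), CH2Cl2, rt
Reagents that add atoms: none
Why: Chan–Lam O-arylation, a room-temperature copper-catalysed oxidative coupling of phenol and boronic acid that leaves the aryl iodide and the aldehyde untouched.

**Step 5**
Reactants: 9 3-[3-(4-iodophenoxy)-4-methoxyphenyl]propanal
Product: 10 2-(4-iodophenoxy)-1-methoxy-4-[(3E)-4-(phenylsulfonyl)but-3-en-1-yl]benzene
Conditions: (EtO)2P(O)CH2SO2Ph, NaH, THF, 0 °C to rt
Reagents that add atoms: diethyl [(phenylsulfonyl)methyl]phosphonate, CCOP(=O)(CS(=O)(=O)c1ccccc1)OCC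
Why: Horner–Wadsworth–Emmons olefination with a sulfonyl-stabilised phosphonate anion gives the (E)-vinyl sulfone selectively and does not touch the aryl iodide.

**Step 6**
Reactants: 4 3-(2-ethenyl-6-methoxyphenoxy)-2H-pyran-2-one; 10 2-(4-iodophenoxy)-1-methoxy-4-[(3E)-4-(phenylsulfonyl)but-3-en-1-yl]benzene
Product: 12 3-{2-methoxy-6-[2-(4-{2-methoxy-5-[(3E)-4-(phenylsulfonyl)but-3-en-1-yl]phenoxy}phenyl)ethyl]phenoxy}-2H-pyran-2-one, via alkylborane 11 (not isolated)
Conditions: 9-BBN, THF, 0 °C to rt; then 10, Pd(dppf)Cl2 (5 mol %), AsPh3, Cs2CO3, DMF/H2O, rt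
Reagents that add atoms: 9-BBN (9-borabicyclo[3.3.1]nonane), B1C2CCCC1CCC2 (its boron unit is in 11 and leaves again on coupling)
Why: Hydroboration/B-alkyl Suzuki–Miyaura coupling, in which 9-BBN adds anti-Markovnikov to the styrene only and the primary alkylborane couples with the aryl iodide at room temperature under mild carbonate conditions that spare the pyranone and the vinyl sulfone, so the saturated bridge forms without a hydrogenation.

**Step 7**
Reactants: 12 3-{2-methoxy-6-[2-(4-{2-methoxy-5-[(3E)-4-(phenylsulfonyl)but-3-en-1-yl]phenoxy}phenyl)ethyl]phenoxy}-2H-pyran-2-one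
Product: 15 marchantin C di-O-methyl ether, via bridged lactone 13 (not isolated), via dihydroarene sulfone 14 (not isolated)
Conditions: o-dichlorobenzene (1 mM), BHT (cat.), 180 °C, 48–72 h
Reagents that add atoms: none
Why: Intramolecular 2-pyranone Diels–Alder/retro-Diels–Alder (CO2 loss)/sulfinic acid elimination cascade with the vinyl sulfone as alkyne equivalent, in which the sulfonyl-bearing carbon bonds to the oxygen-bearing C3 of the pyranone so that the chain ends up meta to the ether oxygen, the cycloaddition closes the 18-membered ring, the two eliminations aromatise ring D, and all transient stereocentres are destroyed.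

**Step 8**
Reactants: 15 marchantin C di-O-methyl ether
Product: 16 marchantin C
Conditions: BBr3 (6 equiv), CH2Cl2, −78 to 0 °C; H2O
Reagents that add atoms: none
Why: Lewis-acid ether cleavage (BBr3 demethylation) removes only the two aryl methyl ethers, the diaryl ethers being inert, and frees the two phenols of the achiral target.

**Compound list**
1 | 3-hydroxy-2H-pyran-2-one | O=C1OC=CC=C1O | starting material
2 | 2-fluoro-3-methoxybenzaldehyde | COc1cccc(C=O)c1F | starting material
3 | 3-(2-formyl-6-methoxyphenoxy)-2H-pyran-2-one | COc1cccc(C=O)c1OC1=CC=COC1=O | intermediate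
4 | 3-(2-ethenyl-6-methoxyphenoxy)-2H-pyran-2-one | COc1cccc(C=C)c1OC1=CC=COC1=O | intermediate
5 | 5-bromo-2-methoxyphenol | COc1ccc(Br)cc1O | starting material
6 | prop-2-en-1-ol (allyl alcohol) | C=CCO | starting material
7 | 3-(3-hydroxy-4-methoxyphenyl)propanal | COc1ccc(CCC=O)cc1O | intermediate
8 | (4-iodophenyl)boronic acid | OB(O)c1ccc(I)cc1 | starting material
9 | 3-[3-(4-iodophenoxy)-4-methoxyphenyl]propanal | COc1ccc(CCC=O)cc1Oc1ccc(I)cc1 | intermediate
10 | 2-(4-iodophenoxy)-1-methoxy-4-[(3E)-4-(phenylsulfonyl)but-3-en-1-yl]benzene | COc1ccc(CC/C=C/S(=O)(=O)c2ccccc2)cc1Oc1ccc(I)cc1 | intermediate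
11 | 3-{2-[2-(9-borabicyclo[3.3.1]nonan-9-yl)ethyl]-6-methoxyphenoxy}-2H-pyran-2-one (alkylborane) | COc1cccc(CCB2C3CCCC2CCC3)c1OC1=CC=COC1=O | intermediate (not isolated)
12 | 3-{2-methoxy-6-[2-(4-{2-methoxy-5-[(3E)-4-(phenylsulfonyl)but-3-en-1-yl]phenoxy}phenyl)ethyl]phenoxy}-2H-pyran-2-one (open-chain precursor) | COc1cccc(CCc2ccc(Oc3cc(CC/C=C/S(=O)(=O)c4ccccc4)ccc3OC)cc2)c1OC1=CC=COC1=O | intermediate
13 | macrocyclic 2-oxabicyclo[2.2.2]oct-7-en-3-one cycloadduct bearing the phenylsulfonyl group (bridged lactone; racemic endo/exo mixture, sulfonyl and chain trans, drawn without stereodescriptors) | COc1cccc(CCc2ccc(Oc3cc(CCC4C(S(=O)(=O)c5ccccc5)C6(O7)C=CC4OC6=O)ccc3OC)cc2)c17 | intermediate (not isolated)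
14 | macrocyclic 6-(phenylsulfonyl)cyclohexa-1,3-diene formed by CO2 loss (dihydroarene sulfone; racemic, drawn without stereodescriptors) | COc1cccc(CCc2ccc(Oc3cc(CCC4C(S(=O)(=O)c5ccccc5)C(O6)=CC=C4)ccc3OC)cc2)c16 | intermediate (not isolated)
15 | marchantin C di-O-methyl ether | COc1ccc2cc1Oc1ccc(cc1)CCc1cccc(OC)c1Oc1cccc(c1)CC2 | intermediate
16 | marchantin C | Oc1ccc2cc1Oc1ccc(cc1)CCc1cccc(O)c1Oc1cccc(c1)CC2 | target

**Step count and risks**
Total steps: 8. Longest linear sequence: 6 (steps 3, 4, 5, 6, 7, 8 from 5-bromo-2-methoxyphenol).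

Most likely to fail, step 7: an 18-membered ring is closed by a cycloaddition that has little entropic help, and a 1,2-disubstituted vinyl sulfone is a sluggish dienophile. The fallback sets out from 4 and 10 and comes back at 15. Ring D is made first and the ring is closed by C–C coupling instead. 4 and 10 (2 equiv) are heated at 1 M in o-dichlorobenzene (170 °C, BHT), where the same cycloaddition, CO2 loss and sulfinic acid loss run intermolecularly and give the open-chain iodo styrene 1-ethenyl-2-(3-{2-[3-(4-iodophenoxy)-4-methoxyphenyl]ethyl}phenoxy)-3-methoxybenzene F1. 9-BBN in THF converts it into the alkylborane 9-{2-[2-(3-{2-[3-(4-iodophenoxy)-4-methoxyphenyl]ethyl}phenoxy)-3-methoxyphenyl]ethyl}-9-borabicyclo[3.3.1]nonane F2. This is closed at 2 mM by an intramolecular B-alkyl Suzuki coupling (Pd(dppf)Cl2, AsPh3, Cs2CO3, DMF/THF/H2O) to 15.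

Second, step 1: the pyranolate is a weak nucleophile and the pyranone may open under hot carbonate. The fallback sets out from 2 and comes back at 4, building the pyranone ring on the ether oxygen instead of arylating a finished pyranone. 2 reacts with the sodium alkoxide of methyl glycolate (NaH, THF, 0 °C) in an SNAr to give methyl 2-(2-formyl-6-methoxyphenoxy)acetate F3. Wittig methylenation (Ph3P=CH2, THF, −78 °C) gives methyl 2-(2-ethenyl-6-methoxyphenoxy)acetate F4. Its lithium enolate (LDA, THF, −78 °C) is condensed with 3-(dimethylamino)acrolein to give, after acidic dehydration, methyl 5-(dimethylamino)-2-(2-ethenyl-6-methoxyphenoxy)penta-2,4-dienoate F5. Warm aqueous HCl/AcOH hydrolyses the enamine and lactonises the enol onto the ester to give 4.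

Third, step 6: 9-BBN and aqueous base meet a pyranone and a Michael acceptor. The fallback sets out from 4 and 10 and comes back at 15, replacing the sp3–sp2 coupling by an sp2–sp2 coupling with late hydrogenation. Heck coupling of 4 with 10 (Pd(OAc)2, Bu4NCl, NaHCO3, DMF, 70 °C) gives the stilbene 3-{2-methoxy-6-[(E)-2-(4-{2-methoxy-5-[(3E)-4-(phenylsulfonyl)but-3-en-1-yl]phenoxy}phenyl)ethenyl]phenoxy}-2H-pyran-2-one F6. The thermal cascade of step 7 then gives the macrocyclic (E)-stilbene analogue of marchantin C di-O-methyl ether F7. Hydrogenation (H2, Pd/C, EtOAc, rt) gives 15.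

**Further compounds**
F1 | step 7 | 1-ethenyl-2-(3-{2-[3-(4-iodophenoxy)-4-methoxyphenyl]ethyl}phenoxy)-3-methoxybenzene | C=Cc1cccc(OC)c1Oc1cccc(CCc2ccc(OC)c(Oc3ccc(I)cc3)c2)c1
F2 | step 7 | 9-{2-[2-(3-{2-[3-(4-iodophenoxy)-4-methoxyphenyl]ethyl}phenoxy)-3-methoxyphenyl]ethyl}-9-borabicyclo[3.3.1]nonane | COc1cccc(CCB2C3CCCC2CCC3)c1Oc1cccc(CCc2ccc(OC)c(Oc3ccc(I)cc3)c2)c1
F3 | step 1 | methyl 2-(2-formyl-6-methoxyphenoxy)acetate | COC(=O)COc1c(OC)cccc1C=O
F4 | step 1 | methyl 2-(2-ethenyl-6-methoxyphenoxy)acetate | COC(=O)COc1c(OC)cccc1C=C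
F5 | step 1 | methyl 5-(dimethylamino)-2-(2-ethenyl-6-methoxyphenoxy)penta-2,4-dienoate (2E/2Z mixture) | COC(=O)C(Oc1c(OC)cccc1C=C)=CC=CN(C)C
F6 | step 6 | 3-{2-methoxy-6-[(E)-2-(4-{2-methoxy-5-[(3E)-4-(phenylsulfonyl)but-3-en-1-yl]phenoxy}phenyl)ethenyl]phenoxy}-2H-pyran-2-one | COc1cccc(/C=C/c2ccc(Oc3cc(CC/C=C/S(=O)(=O)c4ccccc4)ccc3OC)cc2)c1OC1=CC=COC1=O
F7 | step 6 | marchantin C di-O-methyl ether with an (E)-CH=CH bridge between rings B and C | COc1ccc2cc1Oc1ccc(cc1)/C=C/c1cccc(OC)c1Oc1cccc(c1)CC2
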